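If single product simply followed the reagent charged, as the hunch has it, the flask would hold twice the 14.0% of dusk, but the runs do not scale that way.

| flask | substrate | reagent | remark | time |
|---|---|---|---|---|
| dusk | 0.20 M | 0.10 M | run made earlier |  |
| summer | 0.20 M | 0.40 M | run made earlier |  |
| autumn | 0.40 M | 0.20 M | run made earlier |  |
| flask | 0.20 M | 0.200 M |  | 12 d |

| run | time / d | single product / % | substrate / % |
|---|---|---|---|
| dusk | 0.104 | 8.2 | 87.7 |
| dusk | 0.333 | 14.0 | 69.2 |
| dusk | 1.04 | 9.3 | 47.7 |
| dusk | 3.00 | 5.1 | 33.0 |
| dusk | 10.0 | 1.8 | 22.2 |
| summer | 0.104 | 27.8 | 59.8 |
| summer | 0.333 | 29.6 | 25.4 |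
| summer | 1.04 | 14.1 | 5.3 |
| summer | 3.00 | 8.5 | 1.0 |
| summer | 10.0 | 7.1 | 0 |
| autumn | 0.104 | 13.4 | 78.4 |
| autumn | 0.333 | 13.8 | 55.1 |
| autumn | 1.04 | 5.2 | 35.8 |
| autumn | 3.00 | 2.5 | 27.0 |
| autumn | 10.0 | 0.7 | 20.0 |

(scatter of a reading: 0.3 percentage points)

- time, not beyond 12 d, at which the flask holds most single product
- the amount of single product, in percent of the substrate charged, at that time
- earliest time at which at least nineteen twentieths of that best amount are there, in d
- latest time at which they still are, in d

- a species is counted by the substrate in it: one side product counts as two
- on the list of suspects stand: substrate + reagent -> single product + released group; reagent + single product -> double product + released group; reagent + double product -> triple product + released group; single product <-> isomer of the product; substrate + single product -> side product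

Take the reagent balance. Each reagent spent frees one released group W, so, in percent of the substrate charged, W = M + E + 2D + 3T + O/2, with M, E, D, T and O the single product, isomer, double product, triple product and side product. Dusk charges less reagent than substrate, so reagent is the limiting reagent there. The measure carried here is φ = M/r at the highest reading, the share of the charged reagent standing as single product, with r the equivalents of reagent to substrate.

Dusk, at r = 0.500, reads φ = 28.0%. Autumn has the same r at twice the concentrations, and its highest reading lies 0.2 percentage points from dusk's, against a scatter of 0.3 points. Summer, at r = 2.00, reads φ = 14.8%. So φ falls as r grows, and the fall exponent n, the slope of ln φ against ln r, is 0.460. For the flask this reckoning gives φ = 20.4%, hence a best of 20.4%, near 0.333 d, the reading at which dusk, summer and autumn each stand highest.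

The forecast stands a little apart from this reckoning, with 19.5% at 0.3 d and a window from 0.17 d to 0.47 d, and says “The maximum is flat”.

The flask gives 22.6% at 0.298 d, with the window asked for running from 0.198 d to 0.446 d, so its φ is 22.6%, which is 2.2 points above the reckoning.

substrate + reagent → single product + released group (k = 0.540 M⁻¹ h⁻¹); reagent + single product → double product + released group (k = 0.330 M⁻¹ h⁻¹); reagent + double product → triple product + released group (k = 1.60 M⁻¹ h⁻¹); single product ⇌ isomer of the product (K = 2.00, k = 0.0630 h⁻¹); substrate + single product → side product (k = 0.390 M⁻¹ h⁻¹) At 0.219 d the flask makes single product 1.25 times as fast as it uses it up, each step taken net. By 12.0 d that ratio has dropped to 0.724. Carried to the neighbour, the same flask with 0.12 M of reagent, n gives a best of 15.4%, and that neighbour reaches 15.9%.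

(The runs are calculated with constants of no real substance; scatter was added.)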